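Ring D is numbered D1 (carbon bearing the 3-phenylpropanoyl group), D2 (OH), D3 (CH3), D4 (OCH3), D5 (carbon bearing the CH2 bridge to flavone C8) and D6 (OH); rings A, B and C are the flavone.
Retrosynthesis: first the D6 O-ethyl and the flavone 5-O- and 7-O-benzyl bonds are cut, then the ring bonds D5-D6 and D1-D2, which split ring D into a four-carbon 1,3-dioxygenated diene D2-D5 (carrying the flavon-8-ylmethyl group at D5) and a two-carbon 3-ethoxy ynone D6-D1 (carrying the ketone). The diene is cut back at the C2-C3 bond of a 2-methyl β-keto ester, and the side chain at the C8-allyl bond.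
The feature that allows this is the alternating oxygenation of ring D (O at D2, D4 and D6, acyl at D1): D2 and D4 are the ketene acetal and enol ether carbons of the diene, and D6 and D1 are the donor and acceptor carbons of a push-pull alkyne.
Forward: rings A, B and C come with galangin; an allyl group is moved from O7 to C8 (Claisen) and grown into the oxygenated five-carbon diene chain; ring D is closed last in one (4+2) benzannulation with the ynone, and one BCl3 dealkylation ends the route.
Stereochemistry: the target has no stereocentre and no stereogenic double bond; the (Z)-enol ether of the diene, set in the enolisation, only serves reactivity and vanishes on aromatisation.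
Key step: step 13

Remark on the chemistry: the ketene acetal geometry of 18 and 19 and the relative configuration of the two sp3 centres of 26 are not controlled and do not matter, so they are left unspecified; 12, 14, 15, 16 and 24 are racemic; the aryloxyboron species of step 14 are hydrolysed on work-up and are not numbered.
Abbreviation used in names: Ar = 5,7-bis(benzyloxy)-3-methoxy-4-oxo-2-phenyl-4H-chromen-8-yl.

Step 1
Reactants: 1 galangin; 2 allyl bromide
Product: 3 7-(allyloxy)-3,5-dihydroxy-2-phenyl-4H-chromen-4-one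
Conditions: 2 (1.05 equiv), K2CO3 (1.1 equiv), DMF, rt
Reagents that add atoms: none
Why: Williamson etherification; the 7-OH, para to the carbonyl and not hydrogen-bonded, is the most acidic phenol of galangin, so one equivalent of electrophile with a mild base should alkylate it ahead of the 3-OH and the chelated 5-OH.

Step 2
Reactants: 3 7-(allyloxy)-3,5-dihydroxy-2-phenyl-4H-chromen-4-one
Product: 4 7-(allyloxy)-5-hydroxy-3-methoxy-2-phenyl-4H-chromen-4-one
Conditions: MeI, K2CO3, acetone, rt
Reagents that add atoms: iodomethane, CI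
Why: Williamson O-methylation; the 3-hydroxyl is free whereas the 5-OH is locked in a hydrogen bond to the C4 carbonyl and should stay untouched at room temperature.

Step 3
Reactants: 4 7-(allyloxy)-5-hydroxy-3-methoxy-2-phenyl-4H-chromen-4-one
Product: 5 8-allyl-5,7-dihydroxy-3-methoxy-2-phenyl-4H-chromen-4-one
Conditions: PhNEt2, 200 °C
Reagents that add atoms: none
Why: Aromatic Claisen rearrangement ([3,3]-sigmatropic shift, then tautomerisation); in 7-allyloxychromones the C7-C8 bond has the greater double-bond character, so migration to C8 is expected to prevail over C6.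

Step 4
Reactants: 5 8-allyl-5,7-dihydroxy-3-methoxy-2-phenyl-4H-chromen-4-one
Product: 6 8-allyl-5,7-bis(benzyloxy)-3-methoxy-2-phenyl-4H-chromen-4-one
Conditions: BnBr, K2CO3, Bu4NI (cat.), DMF, 70 °C
Reagents that add atoms: benzyl bromide, BrCc1ccccc1
Why: Williamson benzylation; heating in DMF with iodide catalysis overcomes the chelation of the 5-OH, so both phenols are capped before the oxidation, acylation and strong-base steps.

Step 5
Reactants: 6 8-allyl-5,7-bis(benzyloxy)-3-methoxy-2-phenyl-4H-chromen-4-one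
Product: 8 3-Ar-propan-1-ol, via B-alkyl-9-BBN adduct 7 (not isolated)
Conditions: 9-BBN, THF, 0 °C to rt; then H2O2, aq. NaOH, 0 °C
Reagents that add atoms: 9-borabicyclo[3.3.1]nonane, B1C2CCCC1CCC2 (boron and bicyclic frame of 7 only); hydrogen peroxide, OO
Why: Hydroboration-oxidation; 9-BBN adds anti-Markovnikov to the terminal alkene much faster than it touches the vinylogous-ester carbonyl or the tetrasubstituted C2=C3 bond, and cold alkaline peroxide replaces boron by hydroxyl.

Step 6
Reactants: 8 3-Ar-propan-1-ol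
Product: 10 3-Ar-propanoic acid, via aldehyde 9 (not isolated)
Conditions: TEMPO (cat.), PhI(OAc)2, MeCN/H2O, rt
Reagents that add atoms: water, O
Why: Nitroxyl-catalysed alcohol oxidation with a hypervalent iodine terminal oxidant; the primary alcohol goes through aldehyde 9 and its hydrate to the acid without a halogenating co-oxidant that could attack the electron-rich ring A.

Step 7
Reactants: 11 dimethyl methylmalonate
Product: 12 potassium 3-methoxy-2-methyl-3-oxopropanoate (potassium methyl methylmalonate)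
Conditions: KOH (1.0 equiv), MeOH, 0 °C to rt
Reagents that add atoms: potassium hydroxide, [K+].[OH-]
Why: Partial saponification; one equivalent of hydroxide cleaves one ester and the resulting carboxylate shields the second ester from further attack.

Step 8
Reactants: 10 3-Ar-propanoic acid; 12 potassium methyl methylmalonate
Product: 15 methyl 5-Ar-2-methyl-3-oxopentanoate, via acyl imidazolide 13 (not isolated), via acylmalonate half-ester 14 (not isolated)
Conditions: CDI, THF, rt; then 12, MgCl2, Et3N, MeCN, rt to 45 °C; 1 M HCl work-up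
Reagents that add atoms: 1,1'-carbonyldiimidazole, O=C(n1ccnc1)n1ccnc1 (imidazolyl group of 13 only)
Why: Masamune-Brooks homologation (Claisen-type C-acylation of the magnesium malonate half-ester by the acyl imidazolide, then decarboxylation) builds the 2-methyl β-keto ester under near-neutral conditions that spare the chromone and the benzyl ethers.

Step 9
Reactants: 15 methyl 5-Ar-2-methyl-3-oxopentanoate
Product: 17 methyl (2E)-5-Ar-3-methoxy-2-methylpent-2-enoate, via dimethyl ketal 16 (not isolated)
Conditions: HC(OMe)3, TsOH (cat.), MeOH, 60 °C; then PhMe, 100 °C (MeOH distilled off)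
Reagents that add atoms: trimethyl orthoformate, COC(OC)OC
Why: Acid-catalysed ketalisation with the orthoformate, then thermal loss of methanol (enol ether formation), gives the β-methoxy enoate; the (E)-isomer is expected, and either geometry would serve because this double bond becomes the central single bond of the diene.

Step 10
Reactants: 17 methyl (2E)-5-Ar-3-methoxy-2-methylpent-2-enoate
Product: 19 5,7-bis(benzyloxy)-8-[(2Z)-3,5-dimethoxy-4-methyl-5-(trimethylsilyloxy)penta-2,4-dien-1-yl]-3-methoxy-2-phenyl-4H-chromen-4-one, via lithium dienolate 18 (not isolated)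
Conditions: LiN(i-Pr)2, THF, -78 °C; then Me3SiCl, -78 to 0 °C; used crude
Reagents that add atoms: lithium diisopropylamide, CC(C)N([Li])C(C)C (lithium of 18 only); chlorotrimethylsilane, C[Si](C)(C)Cl
Why: Kinetic γ-deprotonation of the β-methoxy enoate and O-silylation of the extended enolate give the vinylogous silyl ketene acetal (Brassard-type diene); the flavonylmethyl group should settle trans to the bulky C2 substituent, which is the (Z)-enol ether.

Step 11
Reactants: 20 3-phenylpropanoyl chloride
Product: 21 N-methoxy-N-methyl-3-phenylpropanamide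
Conditions: MeNH(OMe)·HCl, K2CO3, EtOAc/H2O, 0 °C
Reagents that add atoms: N,O-dimethylhydroxylamine hydrochloride, CNOC.Cl
Why: Schotten-Baumann acylation of the hydroxylamine gives the Weinreb amide.

Step 12
Reactants: 22 ethoxyacetylene; 21 N-methoxy-N-methyl-3-phenylpropanamide
Product: 25 1-ethoxy-5-phenylpent-1-yn-3-one, via lithium ethoxyacetylide 23 (not isolated), via lithium hemiaminal adduct 24 (not isolated)
Conditions: n-BuLi, THF, -78 °C; then 21, -78 to -20 °C; cold pH 7 buffer
Reagents that add atoms: n-butyllithium, [Li]CCCC (lithium of 23 and 24 only)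
Why: Weinreb ketone synthesis; the acetylide adds once, the chelated adduct 24 holds until the quench, and the neutral work-up avoids acid-catalysed hydration of the ynol ether.

Step 13
Reactants: 19 Brassard-type diene; 25 1-ethoxy-5-phenylpent-1-yn-3-one
Product: 27 1-[3-(Ar-methyl)-2-ethoxy-6-hydroxy-4-methoxy-5-methylphenyl]-3-phenylpropan-1-one, via cyclohexadiene cycloadduct 26 (not isolated)
Conditions: 25 (1.5 equiv), PhMe, rt to 60 °C; then SiO2, CH2Cl2, rt
Reagents that add atoms: none
Why: Proposed new method: diene 19 is a vinylogous silyl ketene acetal with its largest HOMO coefficient at the terminal carbon D5, and ynone 25 is a push-pull alkyne whose ketone makes the ethoxy-bearing carbon D6 the electrophilic site, so an asynchronous (4+2) cycloaddition, or its stepwise equivalent of vinylogous Mukaiyama-Michael addition followed by attack of the allenolate carbon D1 on the silyloxycarbenium carbon D2, should give cyclohexa-1,4-diene 26. The closest known reaction type is the Diels-Alder reaction of Brassard-type 1,3-dialkoxy-1-silyloxydienes with alkynyl ketones and propiolates, which gives resorcinol derivatives after loss of an alkoxysilane; a 3-alkoxy ynone as dienophile and a diene substituted at every carbon go beyond it. Ring D closes as a six-membered carbocycle by (4+2) union of the four-carbon unit D2-D5 with the two-carbon unit D6-D1, forming the bonds D5-D6 and D1-D2. The mixed ketal at D2 then collapses with loss of Me3SiOMe to a cyclohexadienone, which tautomerises by shift of the D5 hydrogen to the phenol hydrogen-bonded to the ketone, so no stereocentre remains and none has to be controlled. The step needs head-to-tail regiochemistry and reaction at the alkyne only, and both follow from the substrate: donor oxygens at D2 and D4 against the acceptor at D1 allow only the D5-to-D6 orientation, while the tetrasubstituted, electron-rich C2=C3 bond of the chromone and its vinylogous-ester carbonyl are inert. The outward-pointing flavonylmethyl group of the (Z)-enol ether lets the diene reach the s-cis conformation, and the temperature stays at or below 60 °C because ethyl ynol ethers lose ethene to give ketenes near 100 °C.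

Step 14
Reactants: 27 1-[3-(Ar-methyl)-2-ethoxy-6-hydroxy-4-methoxy-5-methylphenyl]-3-phenylpropan-1-one
Product: 28 8-{[2,4-dihydroxy-6-methoxy-5-methyl-3-(3-phenylpropanoyl)phenyl]methyl}-5,7-dihydroxy-3-methoxy-2-phenyl-4H-chromen-4-one
Conditions: BCl3 (excess), C6HMe5, CH2Cl2, -78 to 20 °C; then H2O, 0 °C
Reagents that add atoms: none
Why: Lewis-acid ether cleavage; BCl3 with pentamethylbenzene as benzyl-cation scavenger removes the two aryl benzyl ethers at low temperature and, on warming, the boron chelated by the aryl ketone cleaves the ortho ethyl ether, while the unchelated D4 methyl ether and the 3-methoxy group (its carbonyl tied up in the 5-O-boron chelate) should survive.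

Compound list
1 | galangin (3,5,7-trihydroxy-2-phenyl-4H-chromen-4-one) | O=c1c(O)c(-c2ccccc2)oc2cc(O)cc(O)c12 | starting material
2 | allyl bromide (3-bromoprop-1-ene) | C=CCBr | starting material
3 | 7-(allyloxy)-3,5-dihydroxy-2-phenyl-4H-chromen-4-one | O=c1c(O)c(-c2ccccc2)oc2cc(OCC=C)cc(O)c12 | intermediate
4 | 7-(allyloxy)-5-hydroxy-3-methoxy-2-phenyl-4H-chromen-4-one | COc1c(-c2ccccc2)oc2cc(OCC=C)cc(O)c2c1=O | intermediate
5 | 8-allyl-5,7-dihydroxy-3-methoxy-2-phenyl-4H-chromen-4-one | COc1c(-c2ccccc2)oc2c(CC=C)c(O)cc(O)c2c1=O | intermediate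
6 | 8-allyl-5,7-bis(benzyloxy)-3-methoxy-2-phenyl-4H-chromen-4-one | COc1c(-c2ccccc2)oc2c(CC=C)c(OCc3ccccc3)cc(OCc3ccccc3)c2c1=O | intermediate
7 | 9-{3-[5,7-bis(benzyloxy)-3-methoxy-4-oxo-2-phenyl-4H-chromen-8-yl]propyl}-9-borabicyclo[3.3.1]nonane (formed in the flask) | B1(CCCc2c(OCc3ccccc3)cc(OCc3ccccc3)c3c(=O)c(OC)c(-c4ccccc4)oc23)C2CCCC1CCC2 | intermediate
8 | 5,7-bis(benzyloxy)-8-(3-hydroxypropyl)-3-methoxy-2-phenyl-4H-chromen-4-one | OCCCc1c(OCc2ccccc2)cc(OCc2ccccc2)c2c(=O)c(OC)c(-c3ccccc3)oc12 | intermediate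
9 | 3-[5,7-bis(benzyloxy)-3-methoxy-4-oxo-2-phenyl-4H-chromen-8-yl]propanal (formed in the flask) | O=CCCc1c(OCc2ccccc2)cc(OCc2ccccc2)c2c(=O)c(OC)c(-c3ccccc3)oc12 | intermediate
10 | 3-[5,7-bis(benzyloxy)-3-methoxy-4-oxo-2-phenyl-4H-chromen-8-yl]propanoic acid | OC(=O)CCc1c(OCc2ccccc2)cc(OCc2ccccc2)c2c(=O)c(OC)c(-c3ccccc3)oc12 | intermediate
11 | dimethyl methylmalonate | COC(=O)C(C)C(=O)OC | starting material
12 | potassium 3-methoxy-2-methyl-3-oxopropanoate (racemic) | COC(=O)C(C)C(=O)[O-].[K+] | intermediate
13 | 1-{3-[5,7-bis(benzyloxy)-3-methoxy-4-oxo-2-phenyl-4H-chromen-8-yl]propanoyl}imidazole (formed in the flask) | O=C(CCc1c(OCc2ccccc2)cc(OCc2ccccc2)c2c(=O)c(OC)c(-c3ccccc3)oc12)n1ccnc1 | intermediate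
14 | 2-{3-[5,7-bis(benzyloxy)-3-methoxy-4-oxo-2-phenyl-4H-chromen-8-yl]propanoyl}-3-methoxy-2-methyl-3-oxopropanoic acid (racemic; formed in the flask as its magnesium salt) | COC(=O)C(C)(C(=O)O)C(=O)CCc1c(OCc2ccccc2)cc(OCc2ccccc2)c2c(=O)c(OC)c(-c3ccccc3)oc12 | intermediate
15 | methyl 5-[5,7-bis(benzyloxy)-3-methoxy-4-oxo-2-phenyl-4H-chromen-8-yl]-2-methyl-3-oxopentanoate (racemic) | COC(=O)C(C)C(=O)CCc1c(OCc2ccccc2)cc(OCc2ccccc2)c2c(=O)c(OC)c(-c3ccccc3)oc12 | intermediate
16 | methyl 5-[5,7-bis(benzyloxy)-3-methoxy-4-oxo-2-phenyl-4H-chromen-8-yl]-3,3-dimethoxy-2-methylpentanoate (racemic; formed in the flask) | COC(=O)C(C)C(OC)(OC)CCc1c(OCc2ccccc2)cc(OCc2ccccc2)c2c(=O)c(OC)c(-c3ccccc3)oc12 | intermediate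
17 | methyl (2E)-5-[5,7-bis(benzyloxy)-3-methoxy-4-oxo-2-phenyl-4H-chromen-8-yl]-3-methoxy-2-methylpent-2-enoate | COC(=O)/C(C)=C(/OC)CCc1c(OCc2ccccc2)cc(OCc2ccccc2)c2c(=O)c(OC)c(-c3ccccc3)oc12 | intermediate
18 | lithium (3Z)-5-[5,7-bis(benzyloxy)-3-methoxy-4-oxo-2-phenyl-4H-chromen-8-yl]-1,3-dimethoxy-2-methylpenta-1,3-dien-1-olate (formed in the flask) | [Li]OC(OC)=C(C)/C(OC)=C/Cc1c(OCc2ccccc2)cc(OCc2ccccc2)c2c(=O)c(OC)c(-c3ccccc3)oc12 | intermediate
19 | 5,7-bis(benzyloxy)-8-[(2Z)-3,5-dimethoxy-4-methyl-5-(trimethylsilyloxy)penta-2,4-dien-1-yl]-3-methoxy-2-phenyl-4H-chromen-4-one | COC(O[Si](C)(C)C)=C(C)/C(OC)=C/Cc1c(OCc2ccccc2)cc(OCc2ccccc2)c2c(=O)c(OC)c(-c3ccccc3)oc12 | intermediate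
20 | 3-phenylpropanoyl chloride | O=C(Cl)CCc1ccccc1 | starting material
21 | N-methoxy-N-methyl-3-phenylpropanamide | CON(C)C(=O)CCc1ccccc1 | intermediate
22 | ethoxyacetylene (ethoxyethyne) | CCOC#C | starting material
23 | lithium ethoxyacetylide (formed in the flask) | CCOC#C[Li] | intermediate
24 | lithium 1-ethoxy-3-[methoxy(methyl)amino]-5-phenylpent-1-yn-3-olate (racemic; formed in the flask) | CCOC#CC(O[Li])(CCc1ccccc1)N(C)OC | intermediate
25 | 1-ethoxy-5-phenylpent-1-yn-3-one | CCOC#CC(=O)CCc1ccccc1 | intermediate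
26 | 5,7-bis(benzyloxy)-8-{[2-ethoxy-4,6-dimethoxy-5-methyl-3-(3-phenylpropanoyl)-4-(trimethylsilyloxy)cyclohexa-2,5-dien-1-yl]methyl}-3-methoxy-2-phenyl-4H-chromen-4-one (mixture of diastereomers; formed in the flask) | CCOC1=C(C(=O)CCc2ccccc2)C(OC)(O[Si](C)(C)C)C(C)=C(OC)C1Cc1c(OCc2ccccc2)cc(OCc2ccccc2)c2c(=O)c(OC)c(-c3ccccc3)oc12 | intermediate
27 | 1-[3-{[5,7-bis(benzyloxy)-3-methoxy-4-oxo-2-phenyl-4H-chromen-8-yl]methyl}-2-ethoxy-6-hydroxy-4-methoxy-5-methylphenyl]-3-phenylpropan-1-one | CCOc1c(C(=O)CCc2ccccc2)c(O)c(C)c(OC)c1Cc1c(OCc2ccccc2)cc(OCc2ccccc2)c2c(=O)c(OC)c(-c3ccccc3)oc12 | intermediate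
28 | 8-{[2,4-dihydroxy-6-methoxy-5-methyl-3-(3-phenylpropanoyl)phenyl]methyl}-5,7-dihydroxy-3-methoxy-2-phenyl-4H-chromen-4-one (CNP0280022.0) | COc1c(C)c(O)c(C(=O)CCc2ccccc2)c(O)c1Cc1c(O)cc(O)c2c(=O)c(OC)c(-c3ccccc3)oc12 | target

Total step count: 14.
Longest linear sequence: 11 steps (steps 1-6, 8-10, 13 and 14, from galangin 1 to 28).

Steps most likely to fail

Step 13 (carries the proposed method). The ethoxy group lowers the electrophilicity of the alkyne, so the addition may be slower than hydrolysis or oligomerisation of the diene or than fragmentation of the ynol ether; the crowded, fully substituted diene may also add once without closing the ring. The fallback uses known chemistry only and does not build ring D by cycloaddition: it takes a preformed acylphloroglucinol and joins it to flavone C8 through the methylene carbon. It sets out from 4 and 20 and comes back to the route at 28.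
- From 4, palladium-catalysed deallylation (Pd(PPh3)4, morpholine, THF) should give 5,7-dihydroxy-3-methoxy-2-phenyl-4H-chromen-4-one F1.
- Mannich reaction of F1 (aq. CH2O, Me2NH, EtOH, rt) at the nucleophilic C8 should give 8-[(dimethylamino)methyl]-5,7-dihydroxy-3-methoxy-2-phenyl-4H-chromen-4-one F2.
- Separately, Friedel-Crafts acylation of commercial 2-methylphloroglucinol with 20 (AlCl3, PhNO2) should give 1-(2,4,6-trihydroxy-3-methylphenyl)-3-phenylpropan-1-one F3.
- Methylation of the only hydroxyl of F3 not chelated to the ketone (Me2SO4, one equivalent, K2CO3, acetone) should give 1-(2,6-dihydroxy-4-methoxy-3-methylphenyl)-3-phenylpropan-1-one F4.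
- Heating F2 with F4 (dioxane, 100 °C) should expel dimethylamine to give the ortho-quinone methide 5-hydroxy-3-methoxy-8-methylidene-2-phenyl-4H-chromene-4,7(8H)-dione F5, which is trapped at the single free ring position of F4 (Michael-type C-alkylation) to give 28.

Step 14. Once the ketone is chelated by the D2 oxygen, removal of the ethyl group at D6 may become slower than demethylation at D4 or at C3, giving incomplete deethylation or over-dealkylation. The fallback changes the ynol ether to one that BCl3 cleaves without carbonyl assistance. It sets out from 21 and 19 and comes back at 28.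
- Propan-2-ol, KH and trichloroethene should give (E)-1,2-dichloro-1-(propan-2-yloxy)ethene F6.
- Two equivalents of n-BuLi convert F6 into lithium isopropoxyacetylide F7.
- F7 adds to 21 to give the lithium hemiaminal adduct F8 and, after neutral quench, 5-phenyl-1-(propan-2-yloxy)pent-1-yn-3-one F9.
- Reaction of F9 with 19 as in step 13 should give the cyclohexadiene cycloadduct F10 and, after loss of Me3SiOMe, 1-[3-(Ar-methyl)-6-hydroxy-4-methoxy-5-methyl-2-(propan-2-yloxy)phenyl]-3-phenylpropan-1-one F11.
- BCl3/C6HMe5 (CH2Cl2, -78 to 0 °C) cleaves isopropyl and benzyl aryl ethers far faster than methyl ethers and should give 28.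

Step 3. The allyl group may migrate to C6 in competition with C8, and the two ring-allylated isomers may be hard to separate. The fallback fixes the C8 position by halogenating the fully protected flavone and coupling. It sets out from 1 and comes back at 6.
- One equivalent of BnBr (K2CO3, DMF, rt) should give 7-(benzyloxy)-3,5-dihydroxy-2-phenyl-4H-chromen-4-one F12.
- MeI/K2CO3 (acetone, rt) should give 7-(benzyloxy)-5-hydroxy-3-methoxy-2-phenyl-4H-chromen-4-one F13.
- BnBr/K2CO3 (DMF, 70 °C) should give 5,7-bis(benzyloxy)-3-methoxy-2-phenyl-4H-chromen-4-one F14.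
- Iodination (I2, CF3CO2Ag, CH2Cl2), which in 5,7-dialkoxyflavones is expected at the less hindered C8, should give 5,7-bis(benzyloxy)-8-iodo-3-methoxy-2-phenyl-4H-chromen-4-one F15.
- Stille coupling of F15 with allyltributylstannane (Pd(PPh3)4, DMF, 90 °C) gives 6, from which step 5 continues.

Further compounds
F1 | step 13 | 5,7-dihydroxy-3-methoxy-2-phenyl-4H-chromen-4-one | COc1c(-c2ccccc2)oc2cc(O)cc(O)c2c1=O
F2 | step 13 | 8-[(dimethylamino)methyl]-5,7-dihydroxy-3-methoxy-2-phenyl-4H-chromen-4-one | COc1c(-c2ccccc2)oc2c(CN(C)C)c(O)cc(O)c2c1=O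
F3 | step 13 | 1-(2,4,6-trihydroxy-3-methylphenyl)-3-phenylpropan-1-one | O=C(CCc1ccccc1)c1c(O)c(C)c(O)cc1O
F4 | step 13 | 1-(2,6-dihydroxy-4-methoxy-3-methylphenyl)-3-phenylpropan-1-one | COc1cc(O)c(C(=O)CCc2ccccc2)c(O)c1C
F5 | step 13 | 5-hydroxy-3-methoxy-8-methylidene-2-phenyl-4H-chromene-4,7(8H)-dione | C=C1C(=O)C=C(O)C2=C1OC(c1ccccc1)=C(OC)C2=O
F6 | step 14 | (E)-1,2-dichloro-1-(propan-2-yloxy)ethene | CC(C)O/C(Cl)=C\Cl
F7 | step 14 | lithium isopropoxyacetylide | CC(C)OC#C[Li]
F8 | step 14 | lithium 3-[methoxy(methyl)amino]-5-phenyl-1-(propan-2-yloxy)pent-1-yn-3-olate | CC(C)OC#CC(O[Li])(CCc1ccccc1)N(C)OC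
F9 | step 14 | 5-phenyl-1-(propan-2-yloxy)pent-1-yn-3-one | CC(C)OC#CC(=O)CCc1ccccc1
F10 | step 14 | 5,7-bis(benzyloxy)-8-{[4,6-dimethoxy-5-methyl-3-(3-phenylpropanoyl)-2-(propan-2-yloxy)-4-(trimethylsilyloxy)cyclohexa-2,5-dien-1-yl]methyl}-3-methoxy-2-phenyl-4H-chromen-4-one | CC(C)OC1=C(C(=O)CCc2ccccc2)C(OC)(O[Si](C)(C)C)C(C)=C(OC)C1Cc1c(OCc2ccccc2)cc(OCc2ccccc2)c2c(=O)c(OC)c(-c3ccccc3)oc12
F11 | step 14 | 1-[3-{[5,7-bis(benzyloxy)-3-methoxy-4-oxo-2-phenyl-4H-chromen-8-yl]methyl}-6-hydroxy-4-methoxy-5-methyl-2-(propan-2-yloxy)phenyl]-3-phenylpropan-1-one | CC(C)Oc1c(C(=O)CCc2ccccc2)c(O)c(C)c(OC)c1Cc1c(OCc2ccccc2)cc(OCc2ccccc2)c2c(=O)c(OC)c(-c3ccccc3)oc12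
F12 | step 3 | 7-(benzyloxy)-3,5-dihydroxy-2-phenyl-4H-chromen-4-one | O=c1c(O)c(-c2ccccc2)oc2cc(OCc3ccccc3)cc(O)c12
F13 | step 3 | 7-(benzyloxy)-5-hydroxy-3-methoxy-2-phenyl-4H-chromen-4-one | COc1c(-c2ccccc2)oc2cc(OCc3ccccc3)cc(O)c2c1=O
F14 | step 3 | 5,7-bis(benzyloxy)-3-methoxy-2-phenyl-4H-chromen-4-one | COc1c(-c2ccccc2)oc2cc(OCc3ccccc3)cc(OCc3ccccc3)c2c1=O
F15 | step 3 | 5,7-bis(benzyloxy)-8-iodo-3-methoxy-2-phenyl-4H-chromen-4-one | COc1c(-c2ccccc2)oc2c(I)c(OCc3ccccc3)cc(OCc3ccccc3)c2c1=O
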